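If free catalyst goes in by portions, the first thing I wanted from the runs was how long the rate of target gain lasts after the last portion.

in all of them: starting material 0.21 M; added ligand 4.4 mM

|  | coupling partner | protic impurity | free catalyst | remark | time |
|---|---|---|---|---|---|
| west | 0.63 M | 0.105 M | 1 mM (in portions, 2) | the very flask that is asked about, followed so far; portions every 80 min |  |
| south-east | 0.63 M | 0.21 M | 1 mM (in portions, 2) | run made earlier; portions every 80 min |  |
| flask | 0.630 M | 0.105 M | 1.0 mM (in portions, 2) | the portions of free catalyst follow each other after 80 min, the first at the start | 8.0 h |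

- west (time / min: target / %): 15.0: 0.7; 30.0: 2.6; 40.0: 0.5; 60.0: 0; 80.0: 3.5; 90.0: 2.4
- south-east (time / h: target / %): 0.417: 0; 0.667: 1.2; 1.00: 1.0; 1.50: 3.7; 2.50: 6.8; 4.00: 12.1; 6.00: 16.6

(scatter of a reading: 1 percentage point)

1. amount of target in percent of the starting material charged, at 1.5 h, 4.0 h and 8.0 h



I read that from the south-east run, taking c(target) as a fraction of the starting material charged. Its gain per hour was, from 2.50 h to 4.00 h and from 4.00 h to 6.00 h:

r(mid) = 0.0353 /h

r(late) = 0.0225 /h

Their window centres lie 1.75 h apart, so

ln(2) × 1.75 h / ln(r(mid)/r(late)) = 2.69 h

This is the rate half-life: the time in which the rate of target gain halves once both portions are in, if the fall is steady. Each rate is a difference of two readings that scatter by 1 percentage point, so it is a rough reading.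

The ladder then ran as follows. The portion interval of 80 min is shorter than the rate half-life. The asked 8.0 h is longer, at 2.97 rate half-lives, so I expected the late course of the west flask to be a fading one, though I was carrying over a reading from the south-east run, which has c(protic impurity) at 0.21 M against 0.105 M in the west flask.

The forecast gave 3.2 %, 15 % and 29 %, and it expected a fade: “The slow fade suggests gradual catalyst loss or substrate depletion.” I kept its first two values and applied the rate half-life to the window after 4.0 h, whose centre lies 3.25 h after that of the window before it:

c(target) at 8.0 h = 23.2 %

My reckoning for 8.0 h is lower than the forecast's value for that time.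

The west flask gave 2.97 %, 14.0 % and 22.3 %.

    starting material + free catalyst ⇌ free catalyst + open intermediate (K = 1.40, k = 151 /M/h)
    free catalyst + open intermediate ⇌ catalyst intermediate (K = 11.0 /M, k = 1920 /M/h)
    coupling partner + catalyst intermediate → free catalyst + target (k = 917 /M/h)
    free catalyst → spent catalyst (k = 0.167 /h)
    free catalyst + added ligand ⇌ idle complex (K = 320 /M, k = 66.6 /M/h)
    starting material + protic impurity → quenched substrate (k = 0.827 /M/h)

The west flask's rate of target gain fell from 0.0441 /h between 1.5 h and 4.0 h to 0.0207 /h between 4.0 h and 8.0 h, a rate half-life of 2.98 h beside the 2.69 h read from the south-east run, and the forecast stood 6.7 points above the flask at 8.0 h. Between 4.00 h and 8.00 h free catalyst in the west flask went from 33.7 % to 19.5 % of the catalyst charged, and starting material from 59.1 % to 43.4 % of its charge.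

The readings are simulated from invented constants.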